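## Structural features

The target is an ent-labdane: a trans-fused decalin in which ring A (C-1 to C-5, C-10) and ring B (C-5 to C-10) share the C-5–C-10 bond, with a six-carbon branched chain on C-9 (labdane numbering throughout). It has five stereocentres. C-2 and C-3 are adjacent carbinol carbons with cis oxygens (equatorial acetoxy at C-2, axial free hydroxyl at C-3), and C-3 sits next to the C-4 gem-dimethyl carbon. C-5, the quaternary methyl-bearing C-10 and C-9 are contiguous along ring B. Ring B holds a trisubstituted C-7=C-8 alkene, and the chain holds an (E)-trisubstituted C-13=C-14 alkene ending in a primary allylic acetate at C-15. The fragile points are the allylic acetate (ionisation, reduction), the mono-acetylated cis-diol (acyl migration between O-2 and O-3) and both trisubstituted alkenes (acid-induced migration, electrophilic oxidants). The real difficulties are the C-9 stereocentre beside the quaternary C-10 with the alkene fixed at C-7=C-8, and telling the two ring-A oxygens apart. The key step uses the fact that C-2 and C-3 are vicinal carbinols flanked by the C-1 methylene and the quaternary C-4: both can come from aldehydes, and joining them closes ring A on a finished ring B with the oxidation pattern in place.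

## Logic of the disconnections

33 ⇒ 32 ⇒ 31. The two acetyl C–O bonds and then the Si–O bond are cut. This removes the only differentiation problem from the ring-forming stage and leaves a diol with one silyl ether. The forward acetylation must discriminate the equatorial C-2 and primary C-15 hydroxyls from the axial, neopentyl C-3 hydroxyl.

31 ⇒ 30. The C-2–C-3 bond is cut, which opens ring A to a 1,6-dialdehyde on an intact ring B. Both carbinol stereocentres and the ring disappear in one cut. The forward reductive coupling must give the cis-diol on the face away from the axial methyls at C-10 and C-4, and must leave two alkenes and an allylic silyl ether alone.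

30 ⇒ 29 ⇒ 28. No skeletal bond is cut; the aldehydes are traced through the diol to two methyl esters. Esters are the form in which the two arms can be carried through base, palladium and copper chemistry. The forward reduction and oxidation must be mild because 30 has an enolisable arm next to a second aldehyde.

28 ⇒ 25 + 8. The C-9–C-11 bond is cut in the allylic (SN2') sense, so the C-7=C-8 alkene of 28 becomes the C-8=C-9 alkene of 25 with a leaving group on C-7. This is the departure from a simple addition of the chain to a C-9 enone followed by allylic transposition, which would leave C-9 without a controlling element. Here the C-7 oxygen, present from the start, is kept and its configuration is transferred to C-9 by anti substitution. The gain is a convergent union with the complete chain. The demand is γ-attack at a carbon beside a quaternary centre.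

25 ⇒ 24 ⇒ 23 ⇒ 22 ⇒ 20. Only functional groups change: the leaving group goes back to the silyl ether, and the C-9 hydrogen goes back through the enol triflate to the C-9 ketone. This links the allylic system to a ketone that conjugate-addition chemistry can deliver. The forward enolisation must not expel the C-7 oxygen.

20 ⇒ 18. The C-8–methyl bond is cut, an enolate alkylation at the only enolisable carbon of the ketone.

18 ⇒ 15 + 16. The C-1–C-10 bond is cut, which removes the quaternary centre. The forward alkylation must occur regiospecifically at the fully substituted enolate carbon and trans to the C-5 substituent.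

15 ⇒ 13 + 14. The C-4–C-5 bond is cut in the conjugate-addition sense, leaving a simple enone whose single stereocentre (C-7) must direct the nucleophile to the opposite face.

13 ⇒ 12 ⇒ 11 ⇒ 9. The C–O bond at C-7 is traced to the C–C bond of the isopropenyl group of 9. The chiral pool supplies the absolute configuration, and the forward degradation must proceed with retention.

8 ⇒ 7 ⇒ 6 ⇒ 5 ⇒ 2 ⇒ 1. After functional-group changes, the C-13–methyl and C-14–C-15 bonds are cut across the alkyne of 1. One syn carbometallation sets the E geometry and two protecting-group operations differentiate the chain ends.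

## Other disconnections considered

Alternative 1: The cut is at C-4–C-5 and C-1–C-10, the same two bonds that steps 9 and 10 make, but formed in one flask on enone 13. A Lewis-acid-mediated transfer of a prenyl unit through its tertiary terminus would be followed by allylation of the released enolate to give A1. In its favour, the stereochemical logic is the same as in the chosen plan (anti to the silyloxy group, then anti to the new C-5 substituent), so on control of C-5 and C-10 it is the equal of the chosen plan. It is the better on step count for these two bonds (one step against two) and on compatibility, since A1 has no ester to interfere with later organometallic steps. Against it, the two vinyl groups of A1 reach the C-2 and C-3 aldehydes only by oxidative cleavage. That cannot be done once the C-7=C-8 and C-13=C-14 alkenes are present. The aldehydes would therefore have to be unmasked early and protected, or ring A closed early by a different reaction (metathesis, then dihydroxylation) and its diol carried protected through all of the ring-B chemistry. The C-9 problem is unchanged. Overall it is mechanistically close to the chosen plan and slightly shorter at the front, but it fits poorly with closing ring A last; the ester oxidation level of the chosen plan keeps C-2 and C-3 masked until one reduction–oxidation pair before the coupling.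

Alternative 2: The cuts are at C-5–C-10 and C-8–C-9; open-chain triene A2 would fold in an intramolecular Diels–Alder reaction to A3, closing both rings. In its favour, two rings, two C–C bonds and four stereocentres would arise in one step, which is clearly better than any single step of the chosen plan. C-3, C-4 and the protected diol come from pantolactone. The C-9/C-10 relationship follows stereospecifically from the enoate geometry, a firmer handle on C-9 than an allylic substitution at a hindered carbon. Against it, the dienophile is a β,β-disubstituted enoate that must form the quaternary C-10, so forcing conditions or Lewis acids would be needed and these endanger the silyloxydiene. The trans ring fusion and the facial sense rest on a remote acetonide. After the cycloaddition the C-7 enol ether must still become the C-7=C-8 alkene and the C-9 ester must be extended by four carbons with an E alkene. A2 itself, with two geometrically defined diene units, needs a long linear sequence. Overall it is a concerted pericyclic construction against the stepwise ionic and radical bond formations chosen here. It is superior in complexity per step and in the certainty of C-9, equal on the final O-2/O-3 differentiation, and probably inferior in total step count and in the risk carried by the single cycloaddition.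

Alternative 3: The cut is at C-3–C-4. (S)-Carvone would serve as ring B with the C-8 methyl, the C-7=C-8 alkene and a C-9 carbonyl already present, and enyne A4 would cyclise under triflic acid to A5. In its favour, this is the shortest way to the decalin. The isopropenyl group is used in full as C-4 and its two methyls, which is better atom economy than the chosen plan, where it is degraded to an oxygen. C-5 and C-10 follow from alkylation trans to the isopropenyl group, and the ring-B methyl and alkene need none of steps 11 to 13. Against it, ring A emerges with one oxygen (C-2, as the enol triflate) and none at C-3. The C-3 hydroxyl would have to be introduced next to the quaternary C-4, and both carbinols set by reductions that must deliver opposite orientations (equatorial at C-2, axial at C-3). The C-9 carbonyl then needs the chain and a hydrogen with control but without a neighbouring stereocentre to relay it, and the strong acid fixes the order of events because the chain would not survive it. Overall it is a cationic ring closure (vinyl cation captured by triflate) against the ketyl coupling. It is better on step economy to the bicycle and on use of the starting material, and weaker on the ring-A oxidation pattern and on C-9, which the chosen plan controls through the C-7 oxygen.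

Key step: step 19

Remark: positions are cited in labdane numbering (C-1 to C-20), also for monocyclic intermediates. Silyl ketene acetal 14 is taken as a purchased reagent (otherwise one step from methyl isobutyrate with LiN(iPr)2 and Me3SiCl). The seco-dialdehyde 30 and the cyclised diol 31 were checked against the target and carry its configuration at C-5, C-9 and C-10, so no structure needed correction.

## Route

Step 1
Reactants: 1 but-3-yn-1-ol
Product: 2 1-[(but-3-yn-1-yloxy)methyl]-4-methoxybenzene
Conditions: NaH, THF/DMF, 0 °C; 4-MeOC6H4CH2Cl, Bu4NI (cat.), rt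
Reagents that add atoms: 4-methoxybenzyl chloride, COc1ccc(CCl)cc1
Why: Williamson ether synthesis on the primary alkoxide (the alkyne C–H is not touched); the arylmethyl ether tolerates Me3Al and is later removed oxidatively beside a silyl ether.

Step 2
Reactants: 2 1-[(but-3-yn-1-yloxy)methyl]-4-methoxybenzene
Product: 5 (2E)-5-[(4-methoxybenzyl)oxy]-3-methylpent-2-en-1-ol, via alkenyl(dimethyl)alane 3 (not isolated), via lithium alkenylalanate 4 (not isolated)
Conditions: Me3Al (3 equiv), Cp2ZrCl2 (0.25 equiv), CH2Cl2, 0 °C → rt; evaporate; n-BuLi, THF/hexane, −78 → 0 °C; (CH2O)n, rt; aq. potassium sodium tartrate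
Reagents that add atoms: trimethylaluminium, C[Al](C)C; formaldehyde (from paraformaldehyde), C=O
Why: Zirconium-catalysed carboalumination adds methyl and aluminium syn across the terminal alkyne with methyl on the inner carbon; the alanate attacks formaldehyde with retention at the alkenyl carbon, so C-13=C-14 is formed as the E isomer.

Step 3
Reactants: 5 (2E)-5-[(4-methoxybenzyl)oxy]-3-methylpent-2-en-1-ol
Product: 6 tert-butyl{[(2E)-5-[(4-methoxybenzyl)oxy]-3-methylpent-2-en-1-yl]oxy}dimethylsilane
Conditions: t-BuMe2SiCl, imidazole, CH2Cl2, 0 °C → rt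
Reagents that add atoms: tert-butyldimethylsilyl chloride, CC(C)(C)[Si](C)(C)Cl
Why: Routine silylation of the primary allylic alcohol; this silyl ether is the C-15 protecting group carried to step 20.

Step 4
Reactants: 6 tert-butyl{[(2E)-5-[(4-methoxybenzyl)oxy]-3-methylpent-2-en-1-yl]oxy}dimethylsilane
Product: 7 (3E)-5-{[tert-butyl(dimethyl)silyl]oxy}-3-methylpent-3-en-1-ol
Conditions: DDQ, CH2Cl2/pH 7 buffer (NaH2PO4/Na2HPO4), 0 °C
Reagents that add atoms: none
Why: Oxidative cleavage of the electron-rich arylmethyl ether (hydride abstraction by DDQ, hydrolysis of the oxocarbenium ion); the silyl ether and the trisubstituted alkene are inert under buffered conditions.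

Step 5
Reactants: 7 (3E)-5-{[tert-butyl(dimethyl)silyl]oxy}-3-methylpent-3-en-1-ol
Product: 8 {[(2E)-5-bromo-3-methylpent-2-en-1-yl]oxy}(tert-butyl)dimethylsilane
Conditions: CBr4, PPh3, CH2Cl2, 0 °C
Reagents that add atoms: carbon tetrabromide, BrC(Br)(Br)Br
Why: Appel bromination of the primary alcohol by SN2 on the alkoxyphosphonium salt under neutral conditions; the hydroxyl is homoallylic, so no allylic transposition can occur.

Step 6
Reactants: 9 (S)-carvone
Product: 11 (1S)-4-methyl-5-oxocyclohex-3-en-1-yl acetate, via methoxy hydroperoxide 10 (not isolated)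
Conditions: O3, CH2Cl2/MeOH, −78 °C; N2 purge; Ac2O, Et3N, DMAP (cat.), −78 °C → rt
Reagents that add atoms: ozone, [O-][O+]=O; methanol, CO
Why: Ozone attacks the electron-rich 1,1-disubstituted alkene and not the enone, and methanol traps the carbonyl oxide as 10. The peracetate of 10 undergoes Criegee rearrangement with migration of the ring carbon and retention at the future C-7, and acetate demethylates the dioxacarbenium ion to leave the acetate.

Step 7
Reactants: 11 (1S)-4-methyl-5-oxocyclohex-3-en-1-yl acetate
Product: 12 (5S)-5-hydroxy-2-methylcyclohex-2-en-1-one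
Conditions: K2CO3 (cat.), MeOH, 0 °C
Reagents that add atoms: none
Why: Base-catalysed transesterification frees the secondary alcohol; the low temperature holds back β-elimination to the dienone and its aromatisation.

Step 8
Reactants: 12 (5S)-5-hydroxy-2-methylcyclohex-2-en-1-one
Product: 13 (5S)-5-{[tert-butyl(dimethyl)silyl]oxy}-2-methylcyclohex-2-en-1-one
Conditions: t-BuMe2SiCl, imidazole, DMF, rt
Reagents that add atoms: tert-butyldimethylsilyl chloride, CC(C)(C)[Si](C)(C)Cl
Why: Silylation gives the base-stable C-7 silyl ether that directs the next two C–C bond formations and later marks the allylic leaving-group site.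

Step 9
Reactants: 13 (5S)-5-{[tert-butyl(dimethyl)silyl]oxy}-2-methylcyclohex-2-en-1-one; 14 [(1-methoxy-2-methylprop-1-en-1-yl)oxy]trimethylsilane
Product: 15 methyl 2-[(1S,5S)-5-{[tert-butyl(dimethyl)silyl]oxy}-2-methyl-3-[(trimethylsilyl)oxy]cyclohex-2-en-1-yl]-2-methylpropanoate
Conditions: HNTf2 (2 mol %), CH2Cl2, −78 °C; Et3N
Reagents that add atoms: none
Why: Mukaiyama–Michael addition catalysed by Me3SiNTf2 formed in situ; the ketene acetal attacks the β-carbon (C-5) anti to the C-7 silyloxy group, and silyl transfer leaves the enol ether regiodefined at C-9/C-10.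

Step 10
Reactants: 15 methyl 2-[(1S,5S)-5-{[tert-butyl(dimethyl)silyl]oxy}-2-methyl-3-[(trimethylsilyl)oxy]cyclohex-2-en-1-yl]-2-methylpropanoate; 16 methyl bromoacetate
Product: 18 methyl 2-[(1S,2R,5S)-5-{[tert-butyl(dimethyl)silyl]oxy}-2-(2-methoxy-2-oxoethyl)-2-methyl-3-oxocyclohexyl]-2-methylpropanoate, via ammonium enolate 17 (not isolated)
Conditions: BnMe3NF (anhydrous, 1.1 equiv), 16 (3 equiv), 4 Å molecular sieves, THF, −20 °C → rt
Reagents that add atoms: none
Why: Fluoride-promoted regiospecific alkylation of a silyl enol ether (desilylation to the naked enolate, then SN2 on the activated bromide). A(1,2) strain with the C-10 methyl holds the C-5 substituent pseudoaxial, so the electrophile enters from the opposite face and the new C-1–C-10 bond is trans to C-4–C-5, creating the quaternary centre.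

Step 11
Reactants: 18 methyl 2-[(1S,2R,5S)-5-{[tert-butyl(dimethyl)silyl]oxy}-2-(2-methoxy-2-oxoethyl)-2-methyl-3-oxocyclohexyl]-2-methylpropanoate
Product: 20 methyl 2-[(1S,2R,4RS,5S)-5-{[tert-butyl(dimethyl)silyl]oxy}-2-(2-methoxy-2-oxoethyl)-2,4-dimethyl-3-oxocyclohexyl]-2-methylpropanoate, via lithium enolate 19 (not isolated)
Conditions: LiN(iPr)2 (1.1 equiv), THF, −78 °C; MeI, DMPU, −78 → −40 °C
Reagents that add atoms: iodomethane, CI
Why: Kinetic enolate methylation; C-8 is the only enolisable position of the ketone (C-10 is quaternary) and lithium enolates of β-silyloxy ketones persist at −78 °C. The C-8 configuration is immaterial because this carbon becomes sp2 in step 12.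

Step 12
Reactants: 20 methyl 2-[(1S,2R,4RS,5S)-5-{[tert-butyl(dimethyl)silyl]oxy}-2-(2-methoxy-2-oxoethyl)-2,4-dimethyl-3-oxocyclohexyl]-2-methylpropanoate
Product: 22 methyl 2-[(1S,2R,5S)-5-{[tert-butyl(dimethyl)silyl]oxy}-2-(2-methoxy-2-oxoethyl)-2,4-dimethyl-3-{[(trifluoromethyl)sulfonyl]oxy}cyclohex-3-en-1-yl]-2-methylpropanoate, via potassium enolate 21 (not isolated)
Conditions: KN(SiMe3)2 (1.2 equiv), THF, −78 °C; N-(5-chloro-2-pyridyl)triflimide, −78 °C
Reagents that add atoms: N-(5-chloropyridin-2-yl)bis(trifluoromethanesulfonyl)imide, FC(F)(F)S(=O)(=O)N(c1ccc(Cl)cn1)S(=O)(=O)C(F)(F)F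
Why: Enol triflate formation; the single remaining α-hydrogen (C-8) is removed and the potassium enolate is O-sulfonylated at −78 °C by the reactive pyridyl triflimide faster than silanolate is expelled from C-7.

Step 13
Reactants: 22 methyl 2-[(1S,2R,5S)-5-{[tert-butyl(dimethyl)silyl]oxy}-2-(2-methoxy-2-oxoethyl)-2,4-dimethyl-3-{[(trifluoromethyl)sulfonyl]oxy}cyclohex-3-en-1-yl]-2-methylpropanoate
Product: 23 methyl 2-[(1S,2S,5S)-5-{[tert-butyl(dimethyl)silyl]oxy}-2-(2-methoxy-2-oxoethyl)-2,4-dimethylcyclohex-3-en-1-yl]-2-methylpropanoate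
Conditions: Pd(OAc)2 (5 mol %), PPh3 (10 mol %), HCO2H, Bu3N, DMF, 60 °C
Reagents that add atoms: none
Why: Palladium-catalysed formate reduction of an enol triflate (oxidative addition to zerovalent palladium, formate exchange, decarboxylation, C–H reductive elimination) gives the C-8=C-9 alkene with hydrogen on C-9; the allylic silyl ether does not ionise.

Step 14
Reactants: 23 methyl 2-[(1S,2S,5S)-5-{[tert-butyl(dimethyl)silyl]oxy}-2-(2-methoxy-2-oxoethyl)-2,4-dimethylcyclohex-3-en-1-yl]-2-methylpropanoate
Product: 24 methyl 2-[(1S,2S,5S)-5-hydroxy-2-(2-methoxy-2-oxoethyl)-2,4-dimethylcyclohex-3-en-1-yl]-2-methylpropanoate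
Conditions: HF·pyridine, pyridine/THF, 0 °C → rt
Reagents that add atoms: none
Why: Fluoride cleavage of the secondary allylic silyl ether under non-basic conditions; the C-7 hydroxyl is trans to the C-5 ester arm and remote from the C-10 arm, so it cannot lactonise.

Step 15
Reactants: 24 methyl 2-[(1S,2S,5S)-5-hydroxy-2-(2-methoxy-2-oxoethyl)-2,4-dimethylcyclohex-3-en-1-yl]-2-methylpropanoate
Product: 25 (1S,4S,5S)-4-(2-methoxy-2-oxoethyl)-5-(1-methoxy-2-methyl-1-oxopropan-2-yl)-2,4-dimethylcyclohex-2-en-1-yl pyridine-2-carboxylate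
Conditions: picolinic acid, DCC, DMAP (cat.), CH2Cl2, rt
Reagents that add atoms: pyridine-2-carboxylic acid, OC(=O)c1ccccn1
Why: Carbodiimide (Steglich) esterification with retention at C-7; the picolinate is a chelating leaving group suited to copper-mediated allylic substitution.

Step 16
Reactants: 25 (1S,4S,5S)-4-(2-methoxy-2-oxoethyl)-5-(1-methoxy-2-methyl-1-oxopropan-2-yl)-2,4-dimethylcyclohex-2-en-1-yl pyridine-2-carboxylate; 8 {[(2E)-5-bromo-3-methylpent-2-en-1-yl]oxy}(tert-butyl)dimethylsilane
Product: 28 methyl 2-[(1S,5R,6S)-5-[(3E)-5-{[tert-butyl(dimethyl)silyl]oxy}-3-methylpent-3-en-1-yl]-6-(2-methoxy-2-oxoethyl)-4,6-dimethylcyclohex-3-en-1-yl]-2-methylpropanoate, via Grignard reagent 26 (not isolated), via magnesium dialkylcuprate 27 (not isolated)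
Conditions: 8 (3 equiv), Mg, THF, rt; CuBr·SMe2 (1.5 equiv), THF, −78 → −40 °C; 25, −60 → 0 °C; aq. NH4Cl
Reagents that add atoms: none
Why: Copper-mediated anti-SN2' substitution of an allylic picolinate. Magnesium chelated by the picolinate activates the pseudoaxial C-7–O bond (pseudoaxial to avoid A(1,2) strain with the C-8 methyl), copper attacks C-9 on the opposite face, and reductive elimination forms C-9–C-11 while the alkene moves to C-7=C-8. The C-7 configuration is thus transferred to C-9 (chain cis to the C-10 methyl), and the cuprate does not add to the methyl esters.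

Step 17
Reactants: 28 methyl 2-[(1S,5R,6S)-5-[(3E)-5-{[tert-butyl(dimethyl)silyl]oxy}-3-methylpent-3-en-1-yl]-6-(2-methoxy-2-oxoethyl)-4,6-dimethylcyclohex-3-en-1-yl]-2-methylpropanoate
Product: 29 2-[(1S,5R,6S)-5-[(3E)-5-{[tert-butyl(dimethyl)silyl]oxy}-3-methylpent-3-en-1-yl]-6-(2-hydroxyethyl)-4,6-dimethylcyclohex-3-en-1-yl]-2-methylpropan-1-ol
Conditions: LiAlH4, THF, 0 °C → rt
Reagents that add atoms: none
Why: Hydride reduction of both esters to primary alcohols (the neopentyl ester needs LiAlH4); the alkenes and the silyl ether are inert.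

Step 18
Reactants: 29 2-[(1S,5R,6S)-5-[(3E)-5-{[tert-butyl(dimethyl)silyl]oxy}-3-methylpent-3-en-1-yl]-6-(2-hydroxyethyl)-4,6-dimethylcyclohex-3-en-1-yl]-2-methylpropan-1-ol
Product: 30 2-[(1S,5R,6S)-5-[(3E)-5-{[tert-butyl(dimethyl)silyl]oxy}-3-methylpent-3-en-1-yl]-4,6-dimethyl-6-(2-oxoethyl)cyclohex-3-en-1-yl]-2-methylpropanal
Conditions: Dess–Martin periodinane, NaHCO3, CH2Cl2, 0 °C → rt; used at once
Reagents that add atoms: none
Why: Dess–Martin oxidation of both primary alcohols under buffered conditions; the dialdehyde is not stored because C-1 is enolisable and could close onto the C-3 aldehyde by aldol reaction.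

Step 19
Reactants: 30 2-[(1S,5R,6S)-5-[(3E)-5-{[tert-butyl(dimethyl)silyl]oxy}-3-methylpent-3-en-1-yl]-4,6-dimethyl-6-(2-oxoethyl)cyclohex-3-en-1-yl]-2-methylpropanal
Product: 31 (2R,3S,4aS,5R,8aS)-5-[(3E)-5-{[tert-butyl(dimethyl)silyl]oxy}-3-methylpent-3-en-1-yl]-1,1,4a,6-tetramethyl-1,2,3,4,4a,5,8,8a-octahydronaphthalene-2,3-diol
Conditions: SmI2 (3 equiv, 0.1 M in THF), t-BuOH (2 equiv), THF (0.01 M), −78 °C → rt
Reagents that add atoms: none
Why: Divalent samarium transfers one electron to the less hindered C-2 aldehyde; the ketyl, bound to trivalent samarium that also holds the C-3 carbonyl oxygen, adds to C-3, and a second electron transfer gives the samarium diolate, which is protonated on work-up. The closest known reaction type is the SmI2-mediated intramolecular pinacol coupling of 1,6-dialdehydes to cis-cyclohexane-1,2-diols. Ring A closes as a six-membered ring by 6-exo attack of the ketyl carbon on the second carbonyl, through a chair in which C-1, C-10, C-5 and C-4 are already fixed by ring B. The cis relation of C-2 and C-3 follows from the chelate, since both oxygens stay on one samarium and hence on one face. Which cis-diol forms is decided by the substrate: the other cis arrangement would put the C-2 oxygen 1,3-diaxial to both the C-10 methyl and the axial C-4 methyl, so the diolate forms on the opposite face and gives the equatorial C-2 and axial C-3 oxygens. The step needs chemoselectivity for the aldehydes over the two trisubstituted alkenes and the allylic silyl ether; leaving out HMPA secures this, because ketyl addition to unactivated alkenes is slow without it. High dilution lets ring closure outrun intermolecular coupling. No existing stereocentre is at risk, since the C-3 aldehyde has no α-hydrogen and C-5, C-9 and C-10 cannot epimerise.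

Step 20
Reactants: 31 (2R,3S,4aS,5R,8aS)-5-[(3E)-5-{[tert-butyl(dimethyl)silyl]oxy}-3-methylpent-3-en-1-yl]-1,1,4a,6-tetramethyl-1,2,3,4,4a,5,8,8a-octahydronaphthalene-2,3-diol
Product: 32 (2R,3S,4aS,5R,8aS)-5-[(3E)-5-hydroxy-3-methylpent-3-en-1-yl]-1,1,4a,6-tetramethyl-1,2,3,4,4a,5,8,8a-octahydronaphthalene-2,3-diol
Conditions: Bu4NF, THF, 0 °C → rt
Reagents that add atoms: none
Why: Fluoride cleavage of the primary silyl ether; the diol and both alkenes are unaffected.

Step 21
Reactants: 32 (2R,3S,4aS,5R,8aS)-5-[(3E)-5-hydroxy-3-methylpent-3-en-1-yl]-1,1,4a,6-tetramethyl-1,2,3,4,4a,5,8,8a-octahydronaphthalene-2,3-diol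
Product: 33 (2S,3R,4aS,8R,8aS)-8-[(3E)-5-(acetyloxy)-3-methylpent-3-en-1-yl]-3-hydroxy-4,4,7,8a-tetramethyl-1,2,3,4,4a,5,8,8a-octahydronaphthalen-2-yl acetate (CNP0254679.1)
Conditions: Ac2O (2.2 equiv), pyridine, CH2Cl2, 0 °C
Reagents that add atoms: acetic anhydride, CC(=O)OC(C)=O
Why: Acylation under steric control: the primary allylic hydroxyl and the equatorial C-2 hydroxyl react, while the axial C-3 hydroxyl beside the gem-dimethyl carbon should not at 0 °C without DMAP.

## Compound list

1 | but-3-yn-1-ol | C#CCCO | starting material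
2 | 1-[(but-3-yn-1-yloxy)methyl]-4-methoxybenzene | COc1ccc(COCCC#C)cc1 | intermediate
3 | [(1E)-4-[(4-methoxybenzyl)oxy]-2-methylbut-1-en-1-yl]dimethylalane | COc1ccc(COCC/C(C)=C/[Al](C)C)cc1 | intermediate (not isolated)
4 | lithium butyl[(1E)-4-[(4-methoxybenzyl)oxy]-2-methylbut-1-en-1-yl]dimethylalanate | [Li+].CCCC[Al-](C)(C)/C=C(\C)CCOCc1ccc(OC)cc1 | intermediate (not isolated)
5 | (2E)-5-[(4-methoxybenzyl)oxy]-3-methylpent-2-en-1-ol | COc1ccc(COCC/C(C)=C/CO)cc1 | intermediate
6 | tert-butyl{[(2E)-5-[(4-methoxybenzyl)oxy]-3-methylpent-2-en-1-yl]oxy}dimethylsilane | COc1ccc(COCC/C(C)=C/CO[Si](C)(C)C(C)(C)C)cc1 | intermediate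
7 | (3E)-5-{[tert-butyl(dimethyl)silyl]oxy}-3-methylpent-3-en-1-ol | OCC/C(C)=C/CO[Si](C)(C)C(C)(C)C | intermediate
8 | {[(2E)-5-bromo-3-methylpent-2-en-1-yl]oxy}(tert-butyl)dimethylsilane | BrCC/C(C)=C/CO[Si](C)(C)C(C)(C)C | intermediate
9 | (S)-carvone, (5S)-2-methyl-5-(prop-1-en-2-yl)cyclohex-2-en-1-one | CC1=CC[C@H](C(C)=C)CC1=O | starting material
10 | (5S)-5-(1-hydroperoxy-1-methoxyethyl)-2-methylcyclohex-2-en-1-one (both epimers at the acetal carbon) | CC1=CC[C@H](C(C)(OC)OO)CC1=O | intermediate (not isolated)
11 | (1S)-4-methyl-5-oxocyclohex-3-en-1-yl acetate | CC1=CC[C@H](OC(C)=O)CC1=O | intermediate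
12 | (5S)-5-hydroxy-2-methylcyclohex-2-en-1-one | CC1=CC[C@H](O)CC1=O | intermediate
13 | (5S)-5-{[tert-butyl(dimethyl)silyl]oxy}-2-methylcyclohex-2-en-1-one | CC1=CC[C@H](O[Si](C)(C)C(C)(C)C)CC1=O | intermediate
14 | [(1-methoxy-2-methylprop-1-en-1-yl)oxy]trimethylsilane | COC(O[Si](C)(C)C)=C(C)C | starting material
15 | methyl 2-[(1S,5S)-5-{[tert-butyl(dimethyl)silyl]oxy}-2-methyl-3-[(trimethylsilyl)oxy]cyclohex-2-en-1-yl]-2-methylpropanoate | COC(=O)C(C)(C)[C@H]1C[C@H](O[Si](C)(C)C(C)(C)C)CC(O[Si](C)(C)C)=C1C | intermediate
16 | methyl bromoacetate | COC(=O)CBr | starting material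
17 | benzyltrimethylammonium C-9/C-10 enolate formed from 15 by loss of the trimethylsilyl group | COC(=O)C(C)(C)[C@H]1C[C@H](O[Si](C)(C)C(C)(C)C)CC([O-])=C1C.C[N+](C)(C)Cc1ccccc1 | intermediate (not isolated)
18 | methyl 2-[(1S,2R,5S)-5-{[tert-butyl(dimethyl)silyl]oxy}-2-(2-methoxy-2-oxoethyl)-2-methyl-3-oxocyclohexyl]-2-methylpropanoate | COC(=O)C[C@@]1(C)C(=O)C[C@@H](O[Si](C)(C)C(C)(C)C)C[C@@H]1C(C)(C)C(=O)OC | intermediate
19 | lithium C-8/C-9 enolate of 18 | COC(=O)C[C@@]1(C)C(O[Li])=C[C@@H](O[Si](C)(C)C(C)(C)C)C[C@@H]1C(C)(C)C(=O)OC | intermediate (not isolated)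
20 | methyl 2-[(1S,2R,4RS,5S)-5-{[tert-butyl(dimethyl)silyl]oxy}-2-(2-methoxy-2-oxoethyl)-2,4-dimethyl-3-oxocyclohexyl]-2-methylpropanoate | COC(=O)C[C@@]1(C)C(=O)C(C)[C@@H](O[Si](C)(C)C(C)(C)C)C[C@@H]1C(C)(C)C(=O)OC | intermediate
21 | potassium C-8/C-9 enolate of 20 | COC(=O)C[C@@]1(C)C(O[K])=C(C)[C@@H](O[Si](C)(C)C(C)(C)C)C[C@@H]1C(C)(C)C(=O)OC | intermediate (not isolated)
22 | methyl 2-[(1S,2R,5S)-5-{[tert-butyl(dimethyl)silyl]oxy}-2-(2-methoxy-2-oxoethyl)-2,4-dimethyl-3-{[(trifluoromethyl)sulfonyl]oxy}cyclohex-3-en-1-yl]-2-methylpropanoate | COC(=O)C[C@@]1(C)C(OS(=O)(=O)C(F)(F)F)=C(C)[C@@H](O[Si](C)(C)C(C)(C)C)C[C@@H]1C(C)(C)C(=O)OC | intermediate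
23 | methyl 2-[(1S,2S,5S)-5-{[tert-butyl(dimethyl)silyl]oxy}-2-(2-methoxy-2-oxoethyl)-2,4-dimethylcyclohex-3-en-1-yl]-2-methylpropanoate | COC(=O)C[C@@]1(C)C=C(C)[C@@H](O[Si](C)(C)C(C)(C)C)C[C@@H]1C(C)(C)C(=O)OC | intermediate
24 | methyl 2-[(1S,2S,5S)-5-hydroxy-2-(2-methoxy-2-oxoethyl)-2,4-dimethylcyclohex-3-en-1-yl]-2-methylpropanoate | COC(=O)C[C@@]1(C)C=C(C)[C@@H](O)C[C@@H]1C(C)(C)C(=O)OC | intermediate
25 | (1S,4S,5S)-4-(2-methoxy-2-oxoethyl)-5-(1-methoxy-2-methyl-1-oxopropan-2-yl)-2,4-dimethylcyclohex-2-en-1-yl pyridine-2-carboxylate | COC(=O)C[C@@]1(C)C=C(C)[C@@H](OC(=O)c2ccccn2)C[C@@H]1C(C)(C)C(=O)OC | intermediate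
26 | bromo[(3E)-5-{[tert-butyl(dimethyl)silyl]oxy}-3-methylpent-3-en-1-yl]magnesium | Br[Mg]CC/C(C)=C/CO[Si](C)(C)C(C)(C)C | intermediate (not isolated)
27 | bromomagnesium bis[(3E)-5-{[tert-butyl(dimethyl)silyl]oxy}-3-methylpent-3-en-1-yl]cuprate | CC(C)(C)[Si](C)(C)OC/C=C(\C)CC[Cu-]CC/C(C)=C/CO[Si](C)(C)C(C)(C)C.Br[Mg+] | intermediate (not isolated)
28 | methyl 2-[(1S,5R,6S)-5-[(3E)-5-{[tert-butyl(dimethyl)silyl]oxy}-3-methylpent-3-en-1-yl]-6-(2-methoxy-2-oxoethyl)-4,6-dimethylcyclohex-3-en-1-yl]-2-methylpropanoate | CC(C)(C)[Si](C)(C)OC/C=C(\C)CC[C@@H]1C(C)=CC[C@H](C(C)(C)C(=O)OC)[C@@]1(C)CC(=O)OC | intermediate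
29 | 2-[(1S,5R,6S)-5-[(3E)-5-{[tert-butyl(dimethyl)silyl]oxy}-3-methylpent-3-en-1-yl]-6-(2-hydroxyethyl)-4,6-dimethylcyclohex-3-en-1-yl]-2-methylpropan-1-ol | CC(C)(C)[Si](C)(C)OC/C=C(\C)CC[C@@H]1C(C)=CC[C@H](C(C)(C)CO)[C@@]1(C)CCO | intermediate
30 | 2-[(1S,5R,6S)-5-[(3E)-5-{[tert-butyl(dimethyl)silyl]oxy}-3-methylpent-3-en-1-yl]-4,6-dimethyl-6-(2-oxoethyl)cyclohex-3-en-1-yl]-2-methylpropanal (2,3-seco-2,3-dialdehyde) | CC(C)(C)[Si](C)(C)OC/C=C(\C)CC[C@@H]1C(C)=CC[C@H](C(C)(C)C=O)[C@@]1(C)CC=O | intermediate
31 | (2R,3S,4aS,5R,8aS)-5-[(3E)-5-{[tert-butyl(dimethyl)silyl]oxy}-3-methylpent-3-en-1-yl]-1,1,4a,6-tetramethyl-1,2,3,4,4a,5,8,8a-octahydronaphthalene-2,3-diol | CC(C)(C)[Si](C)(C)OC/C=C(\C)CC[C@@H]1C(C)=CC[C@@H]2C(C)(C)[C@@H](O)[C@@H](O)C[C@@]12C | intermediate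
32 | (2R,3S,4aS,5R,8aS)-5-[(3E)-5-hydroxy-3-methylpent-3-en-1-yl]-1,1,4a,6-tetramethyl-1,2,3,4,4a,5,8,8a-octahydronaphthalene-2,3-diol | OC/C=C(\C)CC[C@@H]1C(C)=CC[C@@H]2C(C)(C)[C@@H](O)[C@@H](O)C[C@@]12C | intermediate
33 | (2S,3R,4aS,8R,8aS)-8-[(3E)-5-(acetyloxy)-3-methylpent-3-en-1-yl]-3-hydroxy-4,4,7,8a-tetramethyl-1,2,3,4,4a,5,8,8a-octahydronaphthalen-2-yl acetate | CC(=O)OC/C=C(\C)CC[C@@H]1C(C)=CC[C@@H]2C(C)(C)[C@@H](O)[C@@H](OC(C)=O)C[C@@]12C | target

## Step count and least certain steps

Total: 21 steps. Longest linear sequence: 16 steps (steps 6 to 21, from 9). The chain fragment takes steps 1 to 5 and joins in step 16.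

Step 19 (key step). The most likely failure is loss of diastereocontrol: if the second carbonyl is attacked without being held on the same samarium, the two oxygens can end trans (both equatorial). Simple reduction of the hindered C-3 aldehyde, or aldol closure of the dialdehyde before electron transfer, can also compete. Fallback, setting out from 30 and returning at 33: the C-3 carbinol is set by ketone reduction, not by the coupling. The coupling is run as before, and 31 together with its C-3 epimer, trans-diol F1 (same C-2 configuration), is acetylated at the less hindered equatorial C-2 hydroxyl (Ac2O, pyridine). This gives the epimeric 2-acetate F2 together with the 2-acetate of 31. Oxidation with Dess–Martin periodinane converges both on 2-acetoxy-3-ketone F3. LiBH(sBu)3 at −78 °C should approach along the equatorial direction and give the axial alcohol, 2-acetate F4. Bu4NF buffered with AcOH then frees 15-alcohol F5, and acetylation of the primary hydroxyl gives 33.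

Step 16. The organocopper may attack the α-carbon (C-7) instead of the γ-carbon, because C-9 lies next to the quaternary C-10 and is approached on the face of its pseudoaxial methyl. Isomerisation of the allylcopper intermediate before reductive elimination would erode both regio- and stereoselectivity. Fallback, setting out from 22 and 26 and returning at 28: the chain is attached by cross-coupling and the C-9 hydrogen is delivered by a reductive allylic transposition. HF·pyridine converts 22 into hydroxy triflate F6, and Dess–Martin oxidation gives β-triflyloxy enone F7. Grignard reagent 26 and 9-methoxy-9-borabicyclo[3.3.1]nonane give alkylborane F8, which is coupled with F7 (PdCl2(dppf), K3PO4, THF/DMF) to give chain-bearing enone F9. NaBH4 with CeCl3·7H2O should deliver hydride axially, on the face of the C-5 hydrogen, and give the C-7-epimeric allylic alcohol F10 (hydroxyl cis to the C-5 substituent). Mitsunobu displacement with 2-nitrobenzenesulfonylhydrazide (PPh3, diethyl azodicarboxylate, THF, −30 °C → rt) inverts C-7. Loss of sulfinic acid gives the allylic diazene, which transfers hydrogen suprafacially to C-9 with loss of N2 and shifts the alkene to C-7=C-8, giving 28.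

Step 10. C-alkylation at the fully substituted enolate carbon, next to the branched C-5 substituent, may be slow. Proton transfer from the product or from the bromoester, O-alkylation, or attack of fluoride on the secondary silyl ether could then take over. Fallback, setting out from 15 and returning at 18: the arm is introduced as an allyl group through a π-allyl electrophile and then degraded. Palladium-catalysed allylation of the silyl enol ether (allyl methyl carbonate, Pd2(dba)3, PPh3, Bu4N[Ph3SiF2], THF) gives allyl ketone F11, with the same facial preference. Oxidative cleavage (RuCl3 cat., NaIO4, CCl4/MeCN/H2O) gives carboxylic acid F12, and Me3SiCHN2 in MeOH/toluene gives 18.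

Step 12. The tetrasubstituted enolate may expel silanolate from C-7 (E1cB) before it is sulfonylated. Deprotonation of the acetate arm, or acylation of the enolate oxygen by that ester, may also intervene. Fallback, setting out from 20 and returning at 24: the elimination is accepted and the oxygen is reinstalled by an epoxy-ketone transposition. DBU gives enone F13. H2O2 with catalytic NaOH in MeOH at 0 °C should add to C-7 trans to the C-5 substituent, as nucleophiles do on 5-substituted cyclohexenones, giving epoxy ketone F14. Wharton rearrangement (N2H4·H2O, AcOH, MeOH) then gives allylic alcohol 24 directly, replacing steps 12 to 14.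

Step 21. Acetylation may run on to the C-3 hydroxyl, or the acetyl group may migrate from O-2 to O-3 under base, eroding the distinction between the two secondary hydroxyls. Fallback, setting out from 32 and returning at 33: the two acetyl groups are introduced separately and the second is directed by tin. Lipase-catalysed acetylation (Candida antarctica lipase B, vinyl acetate) of the primary hydroxyl gives 15-acetate F15. Bu2SnO in toluene at reflux gives stannylene acetal F16, and acetyl chloride at 0 °C should acylate its equatorial oxygen (O-2), giving 33.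

## Further compounds

F1 | step 19 | C-3 epimer of 31 (trans-2,3-diol, 15-silyl ether) | CC(C)(C)[Si](C)(C)OC/C=C(\C)CC[C@@H]1C(C)=CC[C@@H]2C(C)(C)[C@H](O)[C@@H](O)C[C@@]12C
F2 | step 19 | 2-O-acetyl derivative of F1 | CC(C)(C)[Si](C)(C)OC/C=C(\C)CC[C@@H]1C(C)=CC[C@@H]2C(C)(C)[C@H](O)[C@@H](OC(C)=O)C[C@@]12C
F3 | step 19 | 2-acetoxy-3-ketone (15-silyl ether) | CC(C)(C)[Si](C)(C)OC/C=C(\C)CC[C@@H]1C(C)=CC[C@@H]2C(C)(C)C(=O)[C@@H](OC(C)=O)C[C@@]12C
F4 | step 19 | 2-O-acetyl derivative of 31 (axial 3-hydroxyl, 15-silyl ether) | CC(C)(C)[Si](C)(C)OC/C=C(\C)CC[C@@H]1C(C)=CC[C@@H]2C(C)(C)[C@@H](O)[C@@H](OC(C)=O)C[C@@]12C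
F5 | step 19 | 2-O-acetyl derivative of 32 (free 3- and 15-hydroxyls) | OC/C=C(\C)CC[C@@H]1C(C)=CC[C@@H]2C(C)(C)[C@@H](O)[C@@H](OC(C)=O)C[C@@]12C
F6 | step 16 | C-7 alcohol of enol triflate 22 | COC(=O)C[C@@]1(C)C(OS(=O)(=O)C(F)(F)F)=C(C)[C@@H](O)C[C@@H]1C(C)(C)C(=O)OC
F7 | step 16 | 7-oxo-9-triflyloxy-8-ene diester (β-triflyloxy enone) | COC(=O)C[C@@]1(C)C(OS(=O)(=O)C(F)(F)F)=C(C)C(=O)C[C@@H]1C(C)(C)C(=O)OC
F8 | step 16 | 9-[(3E)-5-{[tert-butyl(dimethyl)silyl]oxy}-3-methylpent-3-en-1-yl]-9-borabicyclo[3.3.1]nonane | CC(C)(C)[Si](C)(C)OC/C=C(\C)CCB1C2CCCC1CCC2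
F9 | step 16 | 7-oxo-8-ene diester bearing the chain on C-9 | CC(C)(C)[Si](C)(C)OC/C=C(\C)CCC1=C(C)C(=O)C[C@H](C(C)(C)C(=O)OC)[C@@]1(C)CC(=O)OC
F10 | step 16 | 7-hydroxy-8-ene diester bearing the chain on C-9, hydroxyl cis to the C-5 substituent | CC(C)(C)[Si](C)(C)OC/C=C(\C)CCC1=C(C)[C@H](O)C[C@H](C(C)(C)C(=O)OC)[C@@]1(C)CC(=O)OC
F11 | step 10 | methyl 2-[(1S,2R,5S)-5-{[tert-butyl(dimethyl)silyl]oxy}-2-methyl-3-oxo-2-(prop-2-en-1-yl)cyclohexyl]-2-methylpropanoate | C=CC[C@@]1(C)C(=O)C[C@@H](O[Si](C)(C)C(C)(C)C)C[C@@H]1C(C)(C)C(=O)OC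
F12 | step 10 | carboxylic acid corresponding to 18 (free acid on the C-10 arm) | OC(=O)C[C@@]1(C)C(=O)C[C@@H](O[Si](C)(C)C(C)(C)C)C[C@@H]1C(C)(C)C(=O)OC
F13 | step 12 | 9-oxo-7-ene diester (enone from 20 by loss of silanol) | COC(=O)C[C@@]1(C)C(=O)C(C)=CC[C@@H]1C(C)(C)C(=O)OC
F14 | step 12 | 7,8-epoxy-9-ketone diester, epoxide trans to the C-5 substituent | COC(=O)C[C@@]1(C)C(=O)[C@@]2(C)O[C@H]2C[C@@H]1C(C)(C)C(=O)OC
F15 | step 21 | 15-O-acetyl derivative of 32 (free 2,3-diol) | CC(=O)OC/C=C(\C)CC[C@@H]1C(C)=CC[C@@H]2C(C)(C)[C@@H](O)[C@@H](O)C[C@@]12C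
F16 | step 21 | 2,3-O-dibutylstannylene acetal of F15 | CC(=O)OC/C=C(\C)CC[C@@H]1C(C)=CC[C@@H]2C(C)(C)[C@H]3O[Sn](CCCC)(CCCC)O[C@H]3C[C@@]12C
A1 | alternative 1 | (2R,3R,5S)-5-{[tert-butyl(dimethyl)silyl]oxy}-2-methyl-3-(2-methylbut-3-en-2-yl)-2-(prop-2-en-1-yl)cyclohexan-1-one | C=CC[C@@]1(C)C(=O)C[C@@H](O[Si](C)(C)C(C)(C)C)C[C@@H]1C(C)(C)C=C
A2 | alternative 2 | ethyl (2E)-4-[(4S,5R)-5-[(3E,5Z)-5-{[tert-butyl(dimethyl)silyl]oxy}-2-methylhepta-3,5-dien-2-yl]-2,2-dimethyl-1,3-dioxolan-4-yl]-3-methylbut-2-enoate | CCOC(=O)/C=C(\C)C[C@@H]1OC(C)(C)O[C@@H]1C(C)(C)/C=C/C(O[Si](C)(C)C(C)(C)C)=C/C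
A3 | alternative 2 | trans-fused cycloadduct: C-9 ethyl ester, C-8 and C-10 methyls, C-6=C-7 silyl enol ether, 2,3-O-isopropylidene | CCOC(=O)[C@@H]1[C@H](C)C(O[Si](C)(C)C(C)(C)C)=C[C@@H]2C(C)(C)[C@H]3OC(C)(C)O[C@H]3C[C@@]12C
A4 | alternative 3 | (5R,6R)-2,6-dimethyl-5-(prop-1-en-2-yl)-6-(prop-2-yn-1-yl)cyclohex-2-en-1-one | O=C1C(C)=CC[C@H](C(C)=C)[C@@]1(C)CC#C
A5 | alternative 3 | (4aR,8aR)-4,4,7,8a-tetramethyl-8-oxo-1,4,4a,5,8,8a-hexahydronaphthalen-2-yl trifluoromethanesulfonate | O=C1C(C)=CC[C@@H]2C(C)(C)C=C(OS(=O)(=O)C(F)(F)F)C[C@@]12C
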